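**Retrosynthetic overview** (germacrane numbering: ring C1–C10, lactone C12(=O)–O–C6 with C7–C11=C13, ester C14 on C10, methyl C15 on C4)

1. Target 23 comes from diene 22 by a late epoxidation of C4=C5; 22 comes from the 8-epi alcohol 19 by Mitsunobu methacryloylation (inversion at C8) and silyl-to-acetyl exchange at O9.
2. Key disconnection C7–C8: the ten-membered ring of 19 is closed by making C7, the normally electrophilic β-carbon of the unsaturated lactone, nucleophilic as an allylchromium (vinylogous homoenolate) and adding it to the C8 aldehyde of 17. This sets C7 and C8 and unveils the α-methylene lactone.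
3. 17 comes from bromomethylbutenolide 9 and acrylate 13 by cross-metathesis (C1=C10), then one-pot silylation and acetal unmasking.
4. 9 comes from divinyl carbinol 6 (carboalumination of hex-1-en-5-yne, acrolein, lipase resolution) by acylation and ring-closing metathesis; 13 comes from an asymmetric Morita–Baylis–Hillman reaction.
5. Ring order: butenolide (step 4), then ten-membered carbocycle (step 8), then epoxide (step 11).

Assumption: simple group-delivering reagents (Me3Al, MeOH, TESOTf, methacrylic acid, Ac2O, mCPBA) are treated as reagents and are not numbered.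
Assumption: only intermediates that accumulate in the flask (organometallics made in situ, first-stage products of one-pot sequences) are numbered as not isolated; fleeting mechanistic species are not.

**Step 1**
Reactants: 1 hex-1-en-5-yne; 2 acrolein
Product: 5 racemic (4E)-5-methylnona-1,4,8-trien-3-ol, via alkenyldimethylalane 3 (not isolated), via lithium alkenylalanate 4 (not isolated)
Conditions: Me3Al, Cp2ZrCl2 (20 mol%), CH2Cl2, 25 °C; evaporate; n-BuLi, hexane/THF, −78 °C; acrolein, −78 to 0 °C; H2O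
Reagents that add atoms: trimethylaluminium C[Al](C)C
Why: Negishi zirconium-catalysed carboalumination adds Me and Al syn across the terminal alkyne only, fixing the (E)-trisubstituted C4=C5 alkene, and the derived alanate adds 1,2 to acrolein to give the racemic C6 carbinol.

**Step 2**
Reactants: 5 racemic (4E)-5-methylnona-1,4,8-trien-3-ol
Product: 6 (3S,4E)-5-methylnona-1,4,8-trien-3-ol
Conditions: Novozym 435 (immobilised Candida antarctica lipase B), vinyl acetate (0.6 equiv), hexane, 25 °C, to about 55% conversion; chromatography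
Reagents that add atoms: none
Why: Lipase kinetic resolution of a secondary alcohol with a small (vinyl) and a large (trisubstituted alkenyl) group follows the Kazlauskas rule, so the R enantiomer is acetylated and the S alcohol (C6 of the target) is recovered.

**Step 3**
Reactants: 6 (3S,4E)-5-methylnona-1,4,8-trien-3-ol; 7 2-(bromomethyl)prop-2-enoic acid
Product: 8 (3S,4E)-5-methylnona-1,4,8-trien-3-yl 2-(bromomethyl)prop-2-enoate
Conditions: DCC, DMAP (5 mol%), CH2Cl2, −10 to 0 °C
Reagents that add atoms: none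
Why: Steglich esterification at low temperature and low DMAP loading acylates the carbinol without touching the stereocentre or displacing the allylic bromide.

**Step 4**
Reactants: 8 (3S,4E)-5-methylnona-1,4,8-trien-3-yl 2-(bromomethyl)prop-2-enoate
Product: 9 (5R)-3-(bromomethyl)-5-[(1E)-2-methylhexa-1,5-dien-1-yl]furan-2(5H)-one
Conditions: second-generation Grubbs catalyst (5 mol%), CH2Cl2 (5 mM), 40 °C
Reagents that add atoms: none
Why: Ring-closing metathesis of an allylic 2-substituted acrylate closes the five-membered butenolide far faster than any other ring available to the triene; the stereocentre is untouched and is now labelled R only because the CIP priorities change.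

**Step 5**
Reactants: 10 1,1,1,3,3,3-hexafluoropropan-2-yl prop-2-enoate; 11 2,2-dimethoxyacetaldehyde
Product: 13 methyl (3S)-3-hydroxy-4,4-dimethoxy-2-methylidenebutanoate, via hexafluoroisopropyl ester 12 (not isolated)
Conditions: β-isocupreidine (10 mol%), DMF, −55 °C; then MeOH, Et3N, 0 to 25 °C
Reagents that add atoms: methanol CO
Why: Hatakeyama's asymmetric Morita–Baylis–Hillman reaction sets the C9 carbinol with the facial sense that gives R adducts from simple aldehydes (here labelled S because the acetal carbon outranks the acrylate carbon), and the activated ester is then methanolysed in the same flask.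

**Step 6**
Reactants: 9 (5R)-3-(bromomethyl)-5-[(1E)-2-methylhexa-1,5-dien-1-yl]furan-2(5H)-one; 13 methyl (3S)-3-hydroxy-4,4-dimethoxy-2-methylidenebutanoate
Product: 14 methyl (2E,6E)-7-[(2R)-4-(bromomethyl)-5-oxo-2,5-dihydrofuran-2-yl]-2-[(1S)-1-hydroxy-2,2-dimethoxyethyl]-6-methylhepta-2,6-dienoate
Conditions: 13 (3 equiv), second-generation Hoveyda–Grubbs catalyst (10 mol%), CH2Cl2, 40 °C, argon sweep
Reagents that add atoms: none
Why: Cross-metathesis of a terminal alkene with a 2-substituted acrylate (as for methacrylates) gives the trisubstituted enoate, and the thermodynamic isomer with C2 trans to the ester is the E geometry the target needs at C1=C10.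

**Step 7**
Reactants: 14 methyl (2E,6E)-7-[(2R)-4-(bromomethyl)-5-oxo-2,5-dihydrofuran-2-yl]-2-[(1S)-1-hydroxy-2,2-dimethoxyethyl]-6-methylhepta-2,6-dienoate
Product: 17 methyl (2E,6E)-7-[(2R)-4-(bromomethyl)-5-oxo-2,5-dihydrofuran-2-yl]-6-methyl-2-[(1S)-2-oxo-1-(triethylsilyloxy)ethyl]hepta-2,6-dienoate, via triethylsilyl ether acetal 15 (not isolated), via collidinium triflate salt 16 (not isolated)
Conditions: TESOTf (3 equiv), 2,4,6-collidine (4.5 equiv), CH2Cl2, 0 °C; then H2O, 0 °C
Reagents that add atoms: triethylsilyl trifluoromethanesulfonate CC[Si](CC)(CC)OS(=O)(=O)C(F)(F)F; water O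
Why: The Fujioka–Kita acetal cleavage (silyl triflate and collidine, then water) silylates O9 and unmasks the C8 aldehyde under non-acidic, non-basic conditions that leave the epimerisable C9 centre, the allylic bromide and the butenolide intact.

**Step 8** (key step)
Reactants: 17 methyl (2E,6E)-7-[(2R)-4-(bromomethyl)-5-oxo-2,5-dihydrofuran-2-yl]-6-methyl-2-[(1S)-2-oxo-1-(triethylsilyloxy)ethyl]hepta-2,6-dienoate
Product: 19 methyl (3aR,4R,5S,6E,10E,11aR)-4-hydroxy-10-methyl-3-methylidene-2-oxo-5-(triethylsilyloxy)-2,3,3a,4,5,8,9,11a-octahydrocyclodeca[b]furan-6-carboxylate, via allylchromium dichloride 18 (not isolated)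
Conditions: CrCl2 (8 equiv), THF, 25 °C, 17 added over 12 h (final 2 mM); then H2O
Reagents that add atoms: none
Why: In this intramolecular Nozaki–Hiyama (Barbier) allylation the allylchromium from the bromomethylbutenolide acts as a vinylogous homoenolate and attacks the C8 aldehyde through C7, anti to the C6 side chain (trans lactone, C7 R); the ring-fixed E-type allyl unit in a chair transition state gives the anti adduct (C8 R), which is also the Felkin–Anh product of the α-silyloxy aldehyde, and allylic transposition releases the exocyclic methylene.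

**Step 9**
Reactants: 19 methyl (3aR,4R,5S,6E,10E,11aR)-4-hydroxy-10-methyl-3-methylidene-2-oxo-5-(triethylsilyloxy)-2,3,3a,4,5,8,9,11a-octahydrocyclodeca[b]furan-6-carboxylate
Product: 20 methyl (3aS,4S,5S,6E,10E,11aR)-10-methyl-3-methylidene-4-(2-methylprop-2-enoyloxy)-2-oxo-5-(triethylsilyloxy)-2,3,3a,4,5,8,9,11a-octahydrocyclodeca[b]furan-6-carboxylate
Conditions: methacrylic acid, PPh3, DIAD, toluene, 0 to 25 °C
Reagents that add atoms: methacrylic acid C=C(C)C(=O)O
Why: Mitsunobu esterification displaces the activated C8 oxygen by SN2 with clean inversion (R to S), installing the methacrylate with the target configuration, and the neighbouring silyl ether cannot participate.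

**Step 10**
Reactants: 20 methyl (3aS,4S,5S,6E,10E,11aR)-10-methyl-3-methylidene-4-(2-methylprop-2-enoyloxy)-2-oxo-5-(triethylsilyloxy)-2,3,3a,4,5,8,9,11a-octahydrocyclodeca[b]furan-6-carboxylate
Product: 22 methyl (3aS,4S,5S,6E,10E,11aR)-5-acetyloxy-10-methyl-3-methylidene-4-(2-methylprop-2-enoyloxy)-2-oxo-2,3,3a,4,5,8,9,11a-octahydrocyclodeca[b]furan-6-carboxylate, via C9 alcohol 21 (not isolated)
Conditions: HF·pyridine, THF/pyridine, 0 °C; then Ac2O, DMAP, 25 °C
Reagents that add atoms: acetic anhydride CC(=O)OC(C)=O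
Why: Fluoride cleaves the triethylsilyl ether and the freed C9 hydroxyl is acetylated at once in the same flask, with retention, before any acyl migration from O8 can occur.

**Step 11**
Reactants: 22 methyl (3aS,4S,5S,6E,10E,11aR)-5-acetyloxy-10-methyl-3-methylidene-4-(2-methylprop-2-enoyloxy)-2-oxo-2,3,3a,4,5,8,9,11a-octahydrocyclodeca[b]furan-6-carboxylate
Product: 23 methyl (1S,2R,4R,7E,9S,10S,11R)-9-acetyloxy-4-methyl-12-methylidene-10-(2-methylprop-2-enoyloxy)-13-oxo-3,14-dioxatricyclo[9.3.0.0^2,4]tetradec-7-ene-8-carboxylate (target)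
Conditions: mCPBA, NaHCO3, CH2Cl2, 0 °C
Reagents that add atoms: 3-chloroperoxybenzoic acid O=C(OO)c1cccc(Cl)c1
Why: Prilezhaev epoxidation picks out C4=C5, the only electron-rich alkene, and attacks its exposed outer face in the ten-membered ring (the inner face is blocked across the ring), which gives the 4R,5R trans-epoxide found in related 6,7-trans-lactone germacranolides.

**Compound list**
1 | hex-1-en-5-yne | C#CCCC=C | starting material
2 | acrolein (prop-2-enal) | C=CC=O | starting material
3 | dimethyl[(1E)-2-methylhexa-1,5-dien-1-yl]alumane | C[Al](C)/C=C(\C)CCC=C | intermediate (not isolated)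
4 | lithium butyl(dimethyl)[(1E)-2-methylhexa-1,5-dien-1-yl]aluminate | [Li+].CCCC[Al-](C)(C)/C=C(\C)CCC=C | intermediate (not isolated)
5 | racemic (4E)-5-methylnona-1,4,8-trien-3-ol | C=CC(O)/C=C(\C)CCC=C | intermediate
6 | (3S,4E)-5-methylnona-1,4,8-trien-3-ol | O[C@@H](C=C)/C=C(\C)CCC=C | intermediate
7 | 2-(bromomethyl)prop-2-enoic acid | C=C(CBr)C(=O)O | starting material
8 | (3S,4E)-5-methylnona-1,4,8-trien-3-yl 2-(bromomethyl)prop-2-enoate | C=C(CBr)C(=O)O[C@@H](C=C)/C=C(\C)CCC=C | intermediate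
9 | (5R)-3-(bromomethyl)-5-[(1E)-2-methylhexa-1,5-dien-1-yl]furan-2(5H)-one | O=C1O[C@H](/C=C(\C)CCC=C)C=C1CBr | intermediate
10 | 1,1,1,3,3,3-hexafluoropropan-2-yl prop-2-enoate | C=CC(=O)OC(C(F)(F)F)C(F)(F)F | starting material
11 | 2,2-dimethoxyacetaldehyde | COC(OC)C=O | starting material
12 | 1,1,1,3,3,3-hexafluoropropan-2-yl (3S)-3-hydroxy-4,4-dimethoxy-2-methylidenebutanoate | C=C(C(=O)OC(C(F)(F)F)C(F)(F)F)[C@@H](C(OC)OC)O | intermediate (not isolated)
13 | methyl (3S)-3-hydroxy-4,4-dimethoxy-2-methylidenebutanoate | C=C(C(=O)OC)[C@@H](C(OC)OC)O | intermediate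
14 | methyl (2E,6E)-7-[(2R)-4-(bromomethyl)-5-oxo-2,5-dihydrofuran-2-yl]-2-[(1S)-1-hydroxy-2,2-dimethoxyethyl]-6-methylhepta-2,6-dienoate | O=C1O[C@H](/C=C(\C)CC/C=C(/C(=O)OC)[C@@H](C(OC)OC)O)C=C1CBr | intermediate
15 | methyl (2E,6E)-7-[(2R)-4-(bromomethyl)-5-oxo-2,5-dihydrofuran-2-yl]-2-[(1S)-2,2-dimethoxy-1-(triethylsilyloxy)ethyl]-6-methylhepta-2,6-dienoate | O=C1O[C@H](/C=C(\C)CC/C=C(/C(=O)OC)[C@@H](C(OC)OC)O[Si](CC)(CC)CC)C=C1CBr | intermediate (not isolated)
16 | 2,4,6-trimethylpyridinium triflate salt from 15, one acetal methoxy at C8 replaced by the pyridinium nitrogen (C8 configuration undefined) | O=C1O[C@H](/C=C(\C)CC/C=C(/C(=O)OC)[C@@H](C(OC)[n+]2c(C)cc(C)cc2C)O[Si](CC)(CC)CC)C=C1CBr.[O-]S(=O)(=O)C(F)(F)F | intermediate (not isolated)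
17 | methyl (2E,6E)-7-[(2R)-4-(bromomethyl)-5-oxo-2,5-dihydrofuran-2-yl]-6-methyl-2-[(1S)-2-oxo-1-(triethylsilyloxy)ethyl]hepta-2,6-dienoate | O=C1O[C@H](/C=C(\C)CC/C=C(/C(=O)OC)[C@@H](C=O)O[Si](CC)(CC)CC)C=C1CBr | intermediate
18 | allylchromium dichloride from 17 (CH2Br replaced by CH2CrCl2) | O=C1O[C@H](/C=C(\C)CC/C=C(/C(=O)OC)[C@@H](C=O)O[Si](CC)(CC)CC)C=C1C[Cr](Cl)Cl | intermediate (not isolated)
19 | methyl (3aR,4R,5S,6E,10E,11aR)-4-hydroxy-10-methyl-3-methylidene-2-oxo-5-(triethylsilyloxy)-2,3,3a,4,5,8,9,11a-octahydrocyclodeca[b]furan-6-carboxylate (6R,7R,8R,9S in germacrane numbering) | O[C@@H]1[C@H]2C(=C)C(=O)O[C@@H]2/C=C(\C)CC/C=C(/C(=O)OC)[C@@H]1O[Si](CC)(CC)CC | intermediate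
20 | methyl (3aS,4S,5S,6E,10E,11aR)-10-methyl-3-methylidene-4-(2-methylprop-2-enoyloxy)-2-oxo-5-(triethylsilyloxy)-2,3,3a,4,5,8,9,11a-octahydrocyclodeca[b]furan-6-carboxylate | C=C(C)C(=O)O[C@H]1[C@H]2C(=C)C(=O)O[C@@H]2/C=C(\C)CC/C=C(/C(=O)OC)[C@@H]1O[Si](CC)(CC)CC | intermediate
21 | methyl (3aS,4S,5S,6E,10E,11aR)-5-hydroxy-10-methyl-3-methylidene-4-(2-methylprop-2-enoyloxy)-2-oxo-2,3,3a,4,5,8,9,11a-octahydrocyclodeca[b]furan-6-carboxylate | C=C(C)C(=O)O[C@H]1[C@H]2C(=C)C(=O)O[C@@H]2/C=C(\C)CC/C=C(/C(=O)OC)[C@@H]1O | intermediate (not isolated)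
22 | methyl (3aS,4S,5S,6E,10E,11aR)-5-acetyloxy-10-methyl-3-methylidene-4-(2-methylprop-2-enoyloxy)-2-oxo-2,3,3a,4,5,8,9,11a-octahydrocyclodeca[b]furan-6-carboxylate | C=C(C)C(=O)O[C@H]1[C@H]2C(=C)C(=O)O[C@@H]2/C=C(\C)CC/C=C(/C(=O)OC)[C@@H]1OC(C)=O | intermediate
23 | methyl (1S,2R,4R,7E,9S,10S,11R)-9-acetyloxy-4-methyl-12-methylidene-10-(2-methylprop-2-enoyloxy)-13-oxo-3,14-dioxatricyclo[9.3.0.0^2,4]tetradec-7-ene-8-carboxylate (CNP0153978.3) | C=C(C)C(=O)O[C@H]1[C@H]2C(=C)C(=O)O[C@@H]2[C@H]2O[C@]2(C)CC/C=C(/C(=O)OC)[C@@H]1OC(C)=O | target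

**Step count and risks**

Total steps: 11. Longest linear sequence: 10 (steps 1–4 and 6–11); step 5 is the convergent branch.

The three steps most likely to fail are 6, 8 and 9.

Step 6 (cross-metathesis of the hindered 2-substituted acrylate 13; low conversion or E/Z mixtures). The fallback reverses the order of the two unions; it sets out from 9 and 13 and comes back to the route at 19. Alcohol 13 is silylated and unmasked by the step-7 protocol (TESOTf, 2,4,6-collidine, then H2O) to methyl (3S)-2-methylidene-4-oxo-3-(triethylsilyloxy)butanoate F1. Butenolide 9 and F1 are then joined by an intermolecular zinc Barbier reaction (Zn, aqueous NH4Cl, THF, 0 °C), which follows the same chair and Felkin–Anh sense and gives the open-chain adduct methyl 2-[(1S,2R)-2-hydroxy-2-{(2R,3R)-2-[(1E)-2-methylhexa-1,5-dien-1-yl]-4-methylidene-5-oxooxolan-3-yl}-1-(triethylsilyloxy)ethyl]prop-2-enoate F2. Ring-closing metathesis of F2 (second-generation Hoveyda–Grubbs catalyst, toluene, 80 °C, 1 mM) forms C1=C10 inside the ring, where the ten-membered ring itself enforces the ring-cis geometry, and delivers 19.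

Step 8 (chromium macrocyclisation; oligomers instead of the ten-membered ring). The fallback closes the same C7–C8 bond with a ketyl instead of an allylmetal; it sets out from 17 and comes back at 19. CsOAc (DMF, 0 °C) exchanges bromide for acetate to give methyl (2E,6E)-7-[(2R)-4-(acetyloxymethyl)-5-oxo-2,5-dihydrofuran-2-yl]-6-methyl-2-[(1S)-2-oxo-1-(triethylsilyloxy)ethyl]hepta-2,6-dienoate F3. SmI2 (2.5 equiv, THF, −78 °C, 1 mM) then turns the aldehyde into a ketyl radical anion, a nucleophilic C8 that adds to C7 of the butenolide anti to the C6 side chain; the resulting samarium enolate expels acetate to leave the exocyclic methylene. Work-up gives 19, and any C8 epimer is separated by chromatography.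

Step 9 (Mitsunobu inversion at the hindered C8 carbinol; elimination or no reaction). The fallback inverts C8 by oxidation and reduction; it sets out from 19 and comes back at 20. Dess–Martin periodinane (NaHCO3, CH2Cl2, 0 °C) gives the ketone methyl (3aS,5S,6E,10E,11aR)-10-methyl-3-methylidene-2,4-dioxo-5-(triethylsilyloxy)-2,3,3a,4,5,8,9,11a-octahydrocyclodeca[b]furan-6-carboxylate F4, which is used at once because C7 can epimerise or the methylene can move into conjugation. Luche reduction (NaBH4, CeCl3·7H2O, MeOH, −78 °C) under Felkin–Anh control of the C9 silyloxy centre gives the 8S alcohol methyl (3aR,4S,5S,6E,10E,11aR)-4-hydroxy-10-methyl-3-methylidene-2-oxo-5-(triethylsilyloxy)-2,3,3a,4,5,8,9,11a-octahydrocyclodeca[b]furan-6-carboxylate F5, and methacrylic anhydride (Et3N, DMAP, CH2Cl2, 0 °C) then gives 20.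

**Further compounds**
F1 | step 6 | methyl (3S)-2-methylidene-4-oxo-3-(triethylsilyloxy)butanoate | C=C(C(=O)OC)[C@@H](C=O)O[Si](CC)(CC)CC
F2 | step 6 | methyl 2-[(1S,2R)-2-hydroxy-2-{(2R,3R)-2-[(1E)-2-methylhexa-1,5-dien-1-yl]-4-methylidene-5-oxooxolan-3-yl}-1-(triethylsilyloxy)ethyl]prop-2-enoate | O[C@H]([C@H]1C(=C)C(=O)O[C@@H]1/C=C(\C)CCC=C)[C@@H](O[Si](CC)(CC)CC)C(=C)C(=O)OC
F3 | step 8 | methyl (2E,6E)-7-[(2R)-4-(acetyloxymethyl)-5-oxo-2,5-dihydrofuran-2-yl]-6-methyl-2-[(1S)-2-oxo-1-(triethylsilyloxy)ethyl]hepta-2,6-dienoate | O=C1O[C@H](/C=C(\C)CC/C=C(/C(=O)OC)[C@@H](C=O)O[Si](CC)(CC)CC)C=C1COC(C)=O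
F4 | step 9 | methyl (3aS,5S,6E,10E,11aR)-10-methyl-3-methylidene-2,4-dioxo-5-(triethylsilyloxy)-2,3,3a,4,5,8,9,11a-octahydrocyclodeca[b]furan-6-carboxylate | O=C1[C@H]2C(=C)C(=O)O[C@@H]2/C=C(\C)CC/C=C(/C(=O)OC)[C@@H]1O[Si](CC)(CC)CC
F5 | step 9 | methyl (3aR,4S,5S,6E,10E,11aR)-4-hydroxy-10-methyl-3-methylidene-2-oxo-5-(triethylsilyloxy)-2,3,3a,4,5,8,9,11a-octahydrocyclodeca[b]furan-6-carboxylate | O[C@H]1[C@H]2C(=C)C(=O)O[C@@H]2/C=C(\C)CC/C=C(/C(=O)OC)[C@@H]1O[Si](CC)(CC)CC
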